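**Retrosynthetic overview**
1. The target follows from its doubly protected form (ring B C2′ oxygen as methoxymethyl ether, allylic oxygen as tert-butyldimethylsilyl ether) by two deprotections.
2. Feature used: in benzoate ring A the carbon bearing the lactone carbonyl (C1) and the carbon bearing the methyl group (C6) are neighbours, like the two sp carbons of a but-2-ynoate, while C2–C5 (diaryl ether oxygen on C3) correspond to C3–C6 of a 4-aryloxy-2H-pyran-2-one. One intramolecular pyranone–alkyne [4+2] cycloaddition with loss of CO2 therefore forms ring A and the 12-membered lactone in the same step.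
3. The cycloaddition substrate comes from esterification of a (3S,4S)-configured Z-alkenyl alcohol with but-2-ynoic acid, after the ring B phenol has been joined to pyranone C4 by addition–elimination on 2-oxo-2H-pyran-4-yl tosylate.
4. The Z-alkenyl phenol comes from reductive opening of 7-(methoxymethoxy)benzofuran (furan C2=C3 becomes the Z-alkene, the furan oxygen becomes the ring B C1′ phenol) and chelation-controlled addition to (S)-2-[(4-methoxybenzyl)oxy]heptanal, itself made by hydrolytic kinetic resolution of 2-pentyloxirane.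
5. Order of rings: ring B is bought as the benzofuran, the pyranone ring is bought and serves as the diene, ring A and the macrolactone are formed last and together.

Key step: step 12

Remark: the target structure fixes only the two carbinol centres (both S) and the Z-alkene; any hindered rotation of the ansa ring is taken as unspecified and is not controlled.

**Route**

Step 1
Reactants: 1 benzofuran-7-ol
Product: 2 7-(methoxymethoxy)-1-benzofuran
Conditions: MOMCl, i-Pr2NEt, CH2Cl2, 0 °C to rt
Reagents that add atoms: chloromethyl methyl ether, COCCl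
Why: Williamson-type O-alkylation of the phenol gives the acetal ether that masks the later ring B C2′ hydroxyl through the reductive, basic and thermal steps; no stereocentre is involved.

Step 2
Reactants: 3 racemic 2-pentyloxirane
Product: 4 (S)-heptane-1,2-diol
Conditions: (R,R)-Co(salen)(OAc) (0.5 mol %; salen = N,N′-bis(3,5-di-tert-butylsalicylidene)cyclohexane-1,2-diamine dianion, trivalent cobalt), H2O (0.45 equiv), THF, 0 °C to rt; unreacted epoxide distilled off
Reagents that add atoms: water, O
Why: Jacobsen hydrolytic kinetic resolution, in which the (R,R) catalyst should hydrate the (S)-epoxide at its terminal carbon with retention at C2, so the later lactone carbinol centre is set by catalyst control.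

Step 3
Reactants: 4 (S)-heptane-1,2-diol
Product: 5 (4S)-2-(4-methoxyphenyl)-4-pentyl-1,3-dioxolane (both acetal epimers)
Conditions: 4-MeOC6H4CH(OMe)2, PPTS (cat.), CH2Cl2, rt
Reagents that add atoms: 4-methoxybenzaldehyde dimethyl acetal, COc1ccc(cc1)C(OC)OC
Why: acid-catalysed transacetalisation of the 1,2-diol leaves the carbinol centre untouched, and both acetal epimers converge in the next step.

Step 4
Reactants: 5 (4S)-2-(4-methoxyphenyl)-4-pentyl-1,3-dioxolane
Product: 6 (S)-2-[(4-methoxybenzyl)oxy]heptan-1-ol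
Conditions: i-Bu2AlH, CH2Cl2, −78 to 0 °C; aq potassium sodium tartrate
Reagents that add atoms: none
Why: regioselective reductive acetal opening, in which the aluminium hydride binds the less hindered primary oxygen and reduces the oxocarbenium ion, leaving the 4-methoxybenzyl group on the secondary oxygen.

Step 5
Reactants: 6 (S)-2-[(4-methoxybenzyl)oxy]heptan-1-ol
Product: 7 (S)-2-[(4-methoxybenzyl)oxy]heptanal
Conditions: Dess–Martin periodinane, CH2Cl2, 0 °C to rt; used at once
Reagents that add atoms: none
Why: Dess–Martin oxidation under non-basic conditions should give the α-alkoxy aldehyde without epimerisation.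

Step 6
Reactants: 2 7-(methoxymethoxy)-1-benzofuran; 7 (S)-2-[(4-methoxybenzyl)oxy]heptanal
Product: 10 2-[(1Z,3S,4S)-3-hydroxy-4-[(4-methoxybenzyl)oxy]non-1-en-1-yl]-6-(methoxymethoxy)phenol, via dilithio species 8 (not isolated), via bromomagnesium species 9 (not isolated)
Conditions: Li powder (2.2 equiv), 4,4′-di-tert-butylbiphenyl (5 mol %), THF, 0 °C; filtered from excess Li; MgBr2·OEt2 (2.2 equiv), −78 to −20 °C; 7 (0.7 equiv) in CH2Cl2, −78 °C; then H2O
Reagents that add atoms: none
Why: arene-catalysed reductive lithiation cleaves the furan O–C2 bond to the (Z)-2-(2-lithiovinyl)phenolate (geometry inherited from the ring and held by O–Li chelation), and after exchange to magnesium the vinyl group adds to the aldehyde through the Cram chelate of the carbonyl and α-alkoxy oxygens, anti to the pentyl group, which should set the new carbinol centre 3S (3,4-syn); the minor 3-epimer is removed by chromatography on base-washed silica.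

Step 7
Reactants: 11 4-hydroxy-2H-pyran-2-one
Product: 12 2-oxo-2H-pyran-4-yl 4-methylbenzenesulfonate
Conditions: TsCl, Et3N, CH2Cl2, 0 °C
Reagents that add atoms: 4-methylbenzenesulfonyl chloride, Cc1ccc(cc1)S(Cl)(=O)=O
Why: O-sulfonylation of the vinylogous acid turns pyranone C4 into an addition–elimination acceptor.

Step 8
Reactants: 10 2-[(1Z,3S,4S)-3-hydroxy-4-[(4-methoxybenzyl)oxy]non-1-en-1-yl]-6-(methoxymethoxy)phenol; 12 2-oxo-2H-pyran-4-yl 4-methylbenzenesulfonate
Product: 13 4-{2-[(1Z,3S,4S)-3-hydroxy-4-[(4-methoxybenzyl)oxy]non-1-en-1-yl]-6-(methoxymethoxy)phenoxy}-2H-pyran-2-one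
Conditions: K2CO3, MeCN, rt
Reagents that add atoms: none
Why: vinylogous acyl substitution (addition–elimination), in which the phenoxide, the only group deprotonated by carbonate, adds at the unhindered pyranone C4 and expels sulfonate, so the crowded ether oxygen is installed without any aryl–oxygen coupling and the secondary alcohol stays free.

Step 9
Reactants: 13 4-{2-[(1Z,3S,4S)-3-hydroxy-4-[(4-methoxybenzyl)oxy]non-1-en-1-yl]-6-(methoxymethoxy)phenoxy}-2H-pyran-2-one
Product: 14 4-{2-[(1Z,3S,4S)-3-[(tert-butyldimethylsilyl)oxy]-4-[(4-methoxybenzyl)oxy]non-1-en-1-yl]-6-(methoxymethoxy)phenoxy}-2H-pyran-2-one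
Conditions: TBSOTf, 2,6-lutidine, CH2Cl2, −78 °C
Reagents that add atoms: tert-butyldimethylsilyl trifluoromethanesulfonate, CC(C)(C)[Si](C)(C)OS(=O)(=O)C(F)(F)F
Why: silyl triflate silylation of the hindered secondary allylic alcohol with a non-nucleophilic base spares the pyranone and retains the configuration at C3.

Step 10
Reactants: 14 4-{2-[(1Z,3S,4S)-3-[(tert-butyldimethylsilyl)oxy]-4-[(4-methoxybenzyl)oxy]non-1-en-1-yl]-6-(methoxymethoxy)phenoxy}-2H-pyran-2-one
Product: 15 4-{2-[(1Z,3S,4S)-3-[(tert-butyldimethylsilyl)oxy]-4-hydroxynon-1-en-1-yl]-6-(methoxymethoxy)phenoxy}-2H-pyran-2-one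
Conditions: DDQ, CH2Cl2/pH 7 phosphate buffer, 0 °C
Reagents that add atoms: none
Why: oxidative cleavage of the 4-methoxybenzyl ether by DDQ under buffered neutral conditions frees only the C4 alcohol and avoids base-induced 1,2-silyl migration.

Step 11
Reactants: 15 4-{2-[(1Z,3S,4S)-3-[(tert-butyldimethylsilyl)oxy]-4-hydroxynon-1-en-1-yl]-6-(methoxymethoxy)phenoxy}-2H-pyran-2-one; 16 but-2-ynoic acid
Product: 17 (1Z,3S,4S)-3-[(tert-butyldimethylsilyl)oxy]-1-{3-(methoxymethoxy)-2-[(2-oxo-2H-pyran-4-yl)oxy]phenyl}non-1-en-4-yl but-2-ynoate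
Conditions: DCC, DMAP (cat.), CH2Cl2, −20 to 0 °C
Reagents that add atoms: none
Why: Steglich esterification acylates the secondary alcohol with retention, with low temperature and catalytic DMAP limiting conjugate addition to the ynoate.

Step 12
Reactants: 17 (1Z,3S,4S)-3-[(tert-butyldimethylsilyl)oxy]-1-{3-(methoxymethoxy)-2-[(2-oxo-2H-pyran-4-yl)oxy]phenyl}non-1-en-4-yl but-2-ynoate
Product: 19 doubly protected macrolactone (target carrying the ring B O-methoxymethyl group plus the allylic O-tert-butyldimethylsilyl group), via bridged cycloadduct 18 (not isolated)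
Conditions: 1,2-dichlorobenzene (0.001 M, slow addition), BHT (cat.), 180 °C, sealed vessel, argon
Reagents that add atoms: none
Why: Proposed new method: a thermal normal-demand [4+2] cycloaddition of the electron-poor but-2-ynoate (2π) across C3 and C6 of the 4-aryloxy-2-pyranone (4π) should give the 2-oxabicyclo[2.2.2]octa-5,7-dien-3-one 18, which loses CO2 by retro-[4+2] under the same conditions, making the sequence irreversible and ending in benzene ring A. The closest known reactions are the intermolecular 2-pyranone–alkyne benzannulation with CO2 extrusion and type 2 intramolecular Diels–Alder reactions (tether on an inner diene carbon) that give meta-bridged rings; their combination in a macrocyclic setting has not been shown. Ring A closes by cycloaddition then cycloreversion (pyranone C3–C6 become ring A C2–C5, the alkyne carbons become C1 and C6), and the 12-membered lactone closes in the same event in the type 2 mode, because the tether leaves pyranone C4 and ends at the ester-bearing alkyne carbon, which therefore sits meta to the ether oxygen. No stereocentre is created in 19: the two bridgehead centres of 18 are erased on aromatisation, so either pyranone face may react, and C3, C4 and the Z-alkene of the chain are not touched. The selectivity needed is regiochemical (ester-bearing carbon to pyranone C3, not C6) and runs against the intrinsic bias of nucleophilic C3; it is secured by the nine-atom tether, since the reversed mode would give a strained 13-membered para-bridged ring, while the Z-alkene and the 1,2-disubstituted ring B fold the ynoate over the pyranone and high dilution suppresses bimolecular cycloaddition.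

Step 13
Reactants: 19 doubly protected macrolactone
Product: 20 allylic O-tert-butyldimethylsilyl ether of the target (ring B phenol free)
Conditions: NaHSO4·SiO2, CH2Cl2 (wet), rt
Reagents that add atoms: none
Why: heterogeneous acid-catalysed hydrolysis selective for phenolic methoxymethyl ethers frees the ring B phenol while the silyl ether still masks the ionisable allylic oxygen; partial loss of the silyl group here would be harmless because it is removed next.

Step 14
Reactants: 20 allylic O-tert-butyldimethylsilyl ether of the target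
Product: 21 CNP0319567.1 (12-membered diaryl ether macrolactone, both carbinol centres S, Z-alkene)
Conditions: HF·pyridine, pyridine, THF, 0 °C to rt
Reagents that add atoms: none
Why: fluoride-driven Si–O cleavage under buffered conditions removes the silyl ether without base, so the lactone should not migrate to the neighbouring hydroxyl and both stereocentres are retained.

**Compound list**
1 | benzofuran-7-ol | Oc1cccc2ccoc12 | starting material
2 | 7-(methoxymethoxy)-1-benzofuran | COCOc1cccc2ccoc12 | intermediate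
3 | 2-pentyloxirane (racemic) | CCCCCC1CO1 | starting material
4 | (S)-heptane-1,2-diol | CCCCC[C@H](O)CO | intermediate
5 | (4S)-2-(4-methoxyphenyl)-4-pentyl-1,3-dioxolane (both acetal epimers) | CCCCC[C@H]1COC(O1)c1ccc(OC)cc1 | intermediate
6 | (S)-2-[(4-methoxybenzyl)oxy]heptan-1-ol | CCCCC[C@H](OCc1ccc(OC)cc1)CO | intermediate
7 | (S)-2-[(4-methoxybenzyl)oxy]heptanal | CCCCC[C@H](OCc1ccc(OC)cc1)C=O | intermediate
8 | lithium 2-[(Z)-2-lithioethenyl]-6-(methoxymethoxy)phenolate | [Li]/C=C\c1cccc(OCOC)c1O[Li] | intermediate (not isolated)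
9 | bromomagnesium 2-[(Z)-2-(bromomagnesio)ethenyl]-6-(methoxymethoxy)phenolate | Br[Mg]/C=C\c1cccc(OCOC)c1O[Mg]Br | intermediate (not isolated)
10 | 2-[(1Z,3S,4S)-3-hydroxy-4-[(4-methoxybenzyl)oxy]non-1-en-1-yl]-6-(methoxymethoxy)phenol | CCCCC[C@H](OCc1ccc(OC)cc1)[C@@H](O)/C=C\c1cccc(OCOC)c1O | intermediate
11 | 4-hydroxy-2H-pyran-2-one | O=C1C=C(O)C=CO1 | starting material
12 | 2-oxo-2H-pyran-4-yl 4-methylbenzenesulfonate | Cc1ccc(cc1)S(=O)(=O)OC1=CC(=O)OC=C1 | intermediate
13 | 4-{2-[(1Z,3S,4S)-3-hydroxy-4-[(4-methoxybenzyl)oxy]non-1-en-1-yl]-6-(methoxymethoxy)phenoxy}-2H-pyran-2-one | CCCCC[C@H](OCc1ccc(OC)cc1)[C@@H](O)/C=C\c1cccc(OCOC)c1OC1=CC(=O)OC=C1 | intermediate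
14 | 4-{2-[(1Z,3S,4S)-3-[(tert-butyldimethylsilyl)oxy]-4-[(4-methoxybenzyl)oxy]non-1-en-1-yl]-6-(methoxymethoxy)phenoxy}-2H-pyran-2-one | CCCCC[C@H](OCc1ccc(OC)cc1)[C@@H](O[Si](C)(C)C(C)(C)C)/C=C\c1cccc(OCOC)c1OC1=CC(=O)OC=C1 | intermediate
15 | 4-{2-[(1Z,3S,4S)-3-[(tert-butyldimethylsilyl)oxy]-4-hydroxynon-1-en-1-yl]-6-(methoxymethoxy)phenoxy}-2H-pyran-2-one | CCCCC[C@H](O)[C@@H](O[Si](C)(C)C(C)(C)C)/C=C\c1cccc(OCOC)c1OC1=CC(=O)OC=C1 | intermediate
16 | but-2-ynoic acid | CC#CC(=O)O | starting material
17 | (1Z,3S,4S)-3-[(tert-butyldimethylsilyl)oxy]-1-{3-(methoxymethoxy)-2-[(2-oxo-2H-pyran-4-yl)oxy]phenyl}non-1-en-4-yl but-2-ynoate | CCCCC[C@H](OC(=O)C#CC)[C@@H](O[Si](C)(C)C(C)(C)C)/C=C\c1cccc(OCOC)c1OC1=CC(=O)OC=C1 | intermediate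
18 | bridged 2-oxabicyclo[2.2.2]octa-5,7-dien-3-one cycloadduct (bridgehead configuration not defined, either face) | CCCCC[C@@H]1OC(=O)C2=C(C)C3OC(=O)C2C(=C3)Oc2c(OCOC)cccc2/C=C\[C@@H]1O[Si](C)(C)C(C)(C)C | intermediate (not isolated)
19 | doubly protected macrolactone (ring B O-methoxymethyl, allylic O-tert-butyldimethylsilyl) | CCCCC[C@@H]1OC(=O)c2cc(ccc2C)Oc2c(OCOC)cccc2/C=C\[C@@H]1O[Si](C)(C)C(C)(C)C | intermediate
20 | allylic O-tert-butyldimethylsilyl ether of the target | CCCCC[C@@H]1OC(=O)c2cc(ccc2C)Oc2c(O)cccc2/C=C\[C@@H]1O[Si](C)(C)C(C)(C)C | intermediate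
21 | CNP0319567.1 | CCCCC[C@@H]1OC(=O)c2cc(ccc2C)Oc2c(O)cccc2/C=C\[C@@H]1O | target

**Step count and risks**
Total steps: 14. Longest linear sequence: 12 (steps 2–6 and 8–14, from 2-pentyloxirane).

Steps most likely to fail:

1. Step 12 (proposed new method). The tethered alkyne may not reach the pyranone face before thermal decomposition, bimolecular cycloaddition may outrun ring closure, or the alkyne may add in the reversed orientation. The fallback uses known chemistry, sets out from 10 and returns at 19. The crowded phenol of 10 is O-arylated with commercial methyl 5-iodo-2-methylbenzoate under Ullmann conditions for hindered phenols (CuI, picolinic acid, K3PO4, DMSO, 80 °C) to give methyl 5-{2-[(1Z,3S,4S)-3-hydroxy-4-[(4-methoxybenzyl)oxy]non-1-en-1-yl]-6-(methoxymethoxy)phenoxy}-2-methylbenzoate F1. Silylation (TBSOTf, 2,6-lutidine, −78 °C) gives the 3-O-tert-butyldimethylsilyl ether of that ester F2. Saponification (LiOH, THF/MeOH/H2O, 40 °C) gives the corresponding 2-methylbenzoic acid F3. DDQ (buffered CH2Cl2) gives the seco acid 5-{2-[(1Z,3S,4S)-3-[(tert-butyldimethylsilyl)oxy]-4-hydroxynon-1-en-1-yl]-6-(methoxymethoxy)phenoxy}-2-methylbenzoic acid F4. Shiina macrolactonisation (2-methyl-6-nitrobenzoic anhydride, DMAP, Et3N, toluene, slow addition at high dilution) closes F4 to 19. In this variant ring A is bought and the 12-membered ring is closed at the ester C–O bond.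

2. Step 6. Electron transfer may also cleave the aryl acetal ether or over-reduce the styrene, and the magnesium chelate may be too weak in THF, giving poor facial selectivity at the aldehyde. The fallback sets out from 2 and 7 and returns at 10; it makes the Z-alkene by alkyne semi-hydrogenation instead. Ozonolysis of the furan double bond of 2 (O3, CH2Cl2/MeOH, −78 °C; Me2S; then K2CO3, MeOH to remove the formate) gives 2-hydroxy-3-(methoxymethoxy)benzaldehyde F5. Ohira–Bestmann homologation (dimethyl (1-diazo-2-oxopropyl)phosphonate, K2CO3, MeOH, rt) gives 2-ethynyl-6-(methoxymethoxy)phenol F6. Silylation (TBSCl, imidazole, DMF) gives tert-butyl[2-ethynyl-6-(methoxymethoxy)phenoxy]dimethylsilane F7. The derived alkynylzinc bromide (n-BuLi, THF, −78 °C; ZnBr2; Et2O) adds to 7 under chelation control to give (3S,4S)-1-{2-[(tert-butyldimethylsilyl)oxy]-3-(methoxymethoxy)phenyl}-4-[(4-methoxybenzyl)oxy]non-1-yn-3-ol F8. Semi-hydrogenation (H2, Pd/CaCO3 poisoned with Pb(OAc)2, quinoline, EtOAc) gives (1Z,3S,4S)-1-{2-[(tert-butyldimethylsilyl)oxy]-3-(methoxymethoxy)phenyl}-4-[(4-methoxybenzyl)oxy]non-1-en-3-ol F9. TBAF (THF, 0 °C) frees the phenol and returns 10.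

3. Step 8. The doubly ortho-substituted phenoxide may attack sulfur (sulfonyl transfer) instead of C4 or add too slowly, and the pyranone may be opened by base. The fallback sets out from 11 and 10 and returns at 13. Compound 11 is converted with n-Bu4NBr and P2O5 (toluene, 100 °C) into 4-bromo-2H-pyran-2-one F10. F10 is joined to 10 by copper-catalysed Ullmann-type C–O coupling (CuI, picolinic acid, K3PO4, MeCN, 50 °C) to give 13. A halide partner excludes sulfonyl transfer, and the copper phenoxide pathway does not rely on the nucleophilicity of the free hindered phenoxide.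

Further compounds
F1 | step 12 | methyl 5-{2-[(1Z,3S,4S)-3-hydroxy-4-[(4-methoxybenzyl)oxy]non-1-en-1-yl]-6-(methoxymethoxy)phenoxy}-2-methylbenzoate | CCCCC[C@H](OCc1ccc(OC)cc1)[C@@H](O)/C=C\c1cccc(OCOC)c1Oc1ccc(C)c(c1)C(=O)OC
F2 | step 12 | methyl 5-{2-[(1Z,3S,4S)-3-[(tert-butyldimethylsilyl)oxy]-4-[(4-methoxybenzyl)oxy]non-1-en-1-yl]-6-(methoxymethoxy)phenoxy}-2-methylbenzoate | CCCCC[C@H](OCc1ccc(OC)cc1)[C@@H](O[Si](C)(C)C(C)(C)C)/C=C\c1cccc(OCOC)c1Oc1ccc(C)c(c1)C(=O)OC
F3 | step 12 | 5-{2-[(1Z,3S,4S)-3-[(tert-butyldimethylsilyl)oxy]-4-[(4-methoxybenzyl)oxy]non-1-en-1-yl]-6-(methoxymethoxy)phenoxy}-2-methylbenzoic acid | CCCCC[C@H](OCc1ccc(OC)cc1)[C@@H](O[Si](C)(C)C(C)(C)C)/C=C\c1cccc(OCOC)c1Oc1ccc(C)c(c1)C(O)=O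
F4 | step 12 | 5-{2-[(1Z,3S,4S)-3-[(tert-butyldimethylsilyl)oxy]-4-hydroxynon-1-en-1-yl]-6-(methoxymethoxy)phenoxy}-2-methylbenzoic acid | CCCCC[C@H](O)[C@@H](O[Si](C)(C)C(C)(C)C)/C=C\c1cccc(OCOC)c1Oc1ccc(C)c(c1)C(O)=O
F5 | step 6 | 2-hydroxy-3-(methoxymethoxy)benzaldehyde | COCOc1cccc(C=O)c1O
F6 | step 6 | 2-ethynyl-6-(methoxymethoxy)phenol | COCOc1cccc(C#C)c1O
F7 | step 6 | tert-butyl[2-ethynyl-6-(methoxymethoxy)phenoxy]dimethylsilane | COCOc1cccc(C#C)c1O[Si](C)(C)C(C)(C)C
F8 | step 6 | (3S,4S)-1-{2-[(tert-butyldimethylsilyl)oxy]-3-(methoxymethoxy)phenyl}-4-[(4-methoxybenzyl)oxy]non-1-yn-3-ol | CCCCC[C@H](OCc1ccc(OC)cc1)[C@@H](O)C#Cc1cccc(OCOC)c1O[Si](C)(C)C(C)(C)C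
F9 | step 6 | (1Z,3S,4S)-1-{2-[(tert-butyldimethylsilyl)oxy]-3-(methoxymethoxy)phenyl}-4-[(4-methoxybenzyl)oxy]non-1-en-3-ol | CCCCC[C@H](OCc1ccc(OC)cc1)[C@@H](O)/C=C\c1cccc(OCOC)c1O[Si](C)(C)C(C)(C)C
F10 | step 8 | 4-bromo-2H-pyran-2-one | BrC1=CC(=O)OC=C1
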